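**Retrosynthetic overview**
1. C-11–C-12 is cut last: a C-12 acid (one carbon shorter after CO2 loss) is joined to 3-methylbuta-1,3-dien-1-yl acetate by a photochemical decarboxylative radical addition that also delivers the E olefin and the acetate.
2. C-9–C-11 comes from a Johnson–Claisen rearrangement of a 7α-allylic alcohol, itself made by α-epoxidation and Wharton transposition of the C-9 enone, so C-9 is relayed from C-5.
3. The 2β,3β-diol comes from Woodward–Prévost cis-hydroxylation of a C-2/C-3 olefin on the hindered face.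
4. Ring A is the only ring formed (ring B is bought): the C-3–C-4 bond and the gem-dimethyl carbon arise from a vinylsilane-terminated cation–olefin cyclisation.
5. Ring B and C-5 are bought as (R)-carvone; C-10 is set by two enolate alkylations (three-carbon arm first, then methyl anti to the isopropenyl group).

Assumption: the SMILES is taken literally, so the target is a labdane with a cis A/B fusion (C-10 methyl, H-5 and the C-9 side chain on one face, the 2,3-diol on the other); labdane locants are used below, α means the face of the C-10 methyl and β the opposite face.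

**Route**

Step 1
Reactants: 1 (R)-(−)-carvone; 2 3-bromo-1-(trimethylsilyl)prop-1-yne
Product: 3 (5R,6S)-2-methyl-5-(prop-1-en-2-yl)-6-[3-(trimethylsilyl)prop-2-yn-1-yl]cyclohex-2-en-1-one
Conditions: LiN(i-Pr)2, THF, −78 °C; then 2, −78 → 0 °C
Reagents that add atoms: none
Why: Kinetic α′-deprotonation of the enone and SN2 enolate alkylation by the propargylic bromide; the arm enters anti to the isopropenyl group, but this centre is re-enolised in step 2.

Step 2
Reactants: 3 (5R,6S)-2-methyl-5-(prop-1-en-2-yl)-6-[3-(trimethylsilyl)prop-2-yn-1-yl]cyclohex-2-en-1-one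
Product: 4 (5S,6R)-2,6-dimethyl-5-(prop-1-en-2-yl)-6-[3-(trimethylsilyl)prop-2-yn-1-yl]cyclohex-2-en-1-one
Conditions: LiN(i-Pr)2, THF, DMPU, −78 °C; MeI, −78 → 0 °C
Reagents that add atoms: iodomethane, CI
Why: Second α′-enolate alkylation, in which iodomethane attacks anti to the neighbouring isopropenyl group; this sets quaternary C-10 with the methyl trans and the three-carbon arm cis to isopropenyl, as the cis ring fusion requires.

Step 3
Reactants: 4 (5S,6R)-2,6-dimethyl-5-(prop-1-en-2-yl)-6-[3-(trimethylsilyl)prop-2-yn-1-yl]cyclohex-2-en-1-one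
Product: 5 (5S,6R)-2,6-dimethyl-5-(prop-1-en-2-yl)-6-[(2Z)-3-(trimethylsilyl)prop-2-en-1-yl]cyclohex-2-en-1-one
Conditions: H2 (1 atm), 5% Pd/CaCO3 poisoned with Pb(OAc)2, quinoline, EtOAc, 23 °C, stopped after 1 equiv H2
Reagents that add atoms: none
Why: Lindlar semihydrogenation adds H2 syn to the silylalkyne faster than to the 1,1-disubstituted or enone olefins, giving the (Z)-vinylsilane needed for endocyclic ring closure.

Step 4
Reactants: 5 (5S,6R)-2,6-dimethyl-5-(prop-1-en-2-yl)-6-[(2Z)-3-(trimethylsilyl)prop-2-en-1-yl]cyclohex-2-en-1-one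
Product: 6 (4aS,8aR)-2,5,5,8a-tetramethyl-4a,5,8,8a-tetrahydronaphthalen-1(4H)-one
Conditions: Tf2NH (5 mol%), (CF3)2CHOH, 0 °C
Reagents that add atoms: none
Why: Vinylsilane-terminated cation–olefin cyclisation: Markovnikov protonation of the isopropenyl group gives the tertiary C-4 cation, the silicon-bearing carbon attacks it 6-endo (β-silyl effect) and loss of silicon to the solvent leaves the C-2/C-3 olefin; the fusion is cis because both arms were fixed cis in step 2.

Step 5
Reactants: 6 (4aS,8aR)-2,5,5,8a-tetramethyl-4a,5,8,8a-tetrahydronaphthalen-1(4H)-one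
Product: 9 (4aS,6R,7S,8aR)-6,7-dihydroxy-2,5,5,8a-tetramethyl-4a,5,6,7,8,8a-hexahydronaphthalen-1(4H)-one, via trans-iodo acetate 7 (not isolated), via cis-hydroxy acetate 8 (not isolated)
Conditions: I2, AgOAc, AcOH, 23 °C; then H2O, 90 °C; then K2CO3, MeOH, 23 °C
Reagents that add atoms: silver acetate, CC(=O)[O-].[Ag+] (both diol oxygens); iodine, II (held only in 7); water, O (held only in the acetyl group of 8)
Why: Woodward–Prévost cis-hydroxylation: iodonium forms on the open α face, acetate opens it trans-diaxially from the β face and its carbonyl oxygen then displaces iodide with inversion, so C-2 and C-3 both receive oxygen on the hindered β face before methanolysis frees the diol.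

Step 6
Reactants: 9 (4aS,6R,7S,8aR)-6,7-dihydroxy-2,5,5,8a-tetramethyl-4a,5,6,7,8,8a-hexahydronaphthalen-1(4H)-one
Product: 10 7α,8α-epoxy-2β,3β-dihydroxy ketone (the α-oxirane of 9 at C-7/C-8; 7R,8R)
Conditions: 30% H2O2, NaOH (0.5 equiv), MeOH, 0 °C
Reagents that add atoms: hydrogen peroxide, OO
Why: Weitz–Scheffer nucleophilic epoxidation, in which hydroperoxide adds to C-7 axially and anti to the bulky C-4 substituent on C-5, giving the α-epoxide.

Step 7
Reactants: 10 7α,8α-epoxy-2β,3β-dihydroxy ketone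
Product: 11 (2R,3S,4aS,7R,8aR)-1,1,4a,6-tetramethyl-1,2,3,4,4a,7,8,8a-octahydronaphthalene-2,3,7-triol
Conditions: N2H4·H2O, AcOH (cat.), MeOH, 0 → 23 °C
Reagents that add atoms: none
Why: Wharton transposition: the epoxy hydrazone collapses with loss of N2 to the C-8/C-9 olefin and the C-7 alcohol, and because the C-7–O bond is never broken the 7α configuration is kept.

Step 8
Reactants: 11 (2R,3S,4aS,7R,8aR)-1,1,4a,6-tetramethyl-1,2,3,4,4a,7,8,8a-octahydronaphthalene-2,3,7-triol
Product: 14 2-[(1R,4aR,6R,7S,8aS)-6,7-dihydroxy-2,5,5,8a-tetramethyl-1,4,4a,5,6,7,8,8a-octahydronaphthalen-1-yl]acetic acid, via triol phenylboronate 12 (not isolated), via ester phenylboronate 13 (not isolated)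
Conditions: PhB(OH)2 (1.05 equiv), MeC(OEt)3, EtCO2H (10 mol%), 140 °C; then LiOH, 30% H2O2, THF–H2O, 0 → 23 °C; HCl to pH 3
Reagents that add atoms: triethyl orthoacetate, CCOC(C)(OCC)OCC (C-11 and C-12); lithium hydroxide, [Li+].[OH-] (acid OH oxygen); phenylboronic acid, OB(O)c1ccccc1 (held only in 12 and 13)
Why: Johnson–Claisen [3,3] rearrangement with the cis-diol masked in the flask as its cyclic phenylboronate; the suprafacial shift forms C-9–C-11 on the α face from which the C-7–O bond leaves, which sets C-9 and restores the C-7/C-8 olefin, and alkaline peroxide then cleaves the ester and the boronate.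

Step 9
Reactants: 15 3-methylbut-2-enal
Product: 16 (1E)-3-methylbuta-1,3-dien-1-yl acetate
Conditions: isopropenyl acetate, TsOH·H2O (cat.), 95 °C, acetone distilled off
Reagents that add atoms: isopropenyl acetate, CC(=C)OC(C)=O
Why: Acid-catalysed transfer acetylation of the dienol of the enal (enol acetate formation driven by loss of acetone); the geometry of the enol acetate bond does not matter because that bond becomes single in step 10.

Step 10
Reactants: 14 2-[(1R,4aR,6R,7S,8aS)-6,7-dihydroxy-2,5,5,8a-tetramethyl-1,4,4a,5,6,7,8,8a-octahydronaphthalen-1-yl]acetic acid; 16 (1E)-3-methylbuta-1,3-dien-1-yl acetate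
Product: 17 (2E)-5-[(1R,4aR,6R,7S,8aS)-6,7-dihydroxy-2,5,5,8a-tetramethyl-1,4,4a,5,6,7,8,8a-octahydronaphthalen-1-yl]-3-methylpent-2-en-1-yl acetate
Conditions: 16 (5 equiv), 9-(2-chlorophenyl)acridine (10 mol%), CH2Cl2 (0.5 M), 400 nm LEDs, 25 °C, N2
Reagents that add atoms: none
Why: Proposed new method: acridine-photocatalysed decarboxylative 1,4-hydroalkylation of a 1-acyloxy-1,3-diene; the hydrogen-bonded acid–acridine pair undergoes proton-coupled electron transfer at 400 nm, loss of CO2 gives the primary C-11 radical, this adds only to the unsubstituted CH2 terminus of the s-trans diene (the other terminus carries OAc) to give a configurationally stable (E)-1-acetoxy-3-methylallyl radical, and hydrogen-atom return from the acridinyl radical at the less hindered oxygen-bearing terminus C-15 gives the E trisubstituted olefin and the allylic acetate while regenerating the acridine; the closest known reactions are acridine-photocatalysed decarboxylative conjugate (Giese) additions of free carboxylic acids and radical 1,4-hydrofunctionalisations of isoprene-type dienes; no stereocentre is formed and C-9 is untouched.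

**Compound list**
1 | (R)-(−)-carvone, (5R)-2-methyl-5-(prop-1-en-2-yl)cyclohex-2-en-1-one | CC1=CC[C@H](CC1=O)C(C)=C | starting material
2 | 3-bromo-1-(trimethylsilyl)prop-1-yne | BrCC#C[Si](C)(C)C | starting material
3 | (5R,6S)-2-methyl-5-(prop-1-en-2-yl)-6-[3-(trimethylsilyl)prop-2-yn-1-yl]cyclohex-2-en-1-one (arm trans to isopropenyl) | O=C1C(C)=CC[C@@H](C(C)=C)[C@@H]1CC#C[Si](C)(C)C | intermediate
4 | (5S,6R)-2,6-dimethyl-5-(prop-1-en-2-yl)-6-[3-(trimethylsilyl)prop-2-yn-1-yl]cyclohex-2-en-1-one (methyl trans, arm cis to isopropenyl) | O=C1C(C)=CC[C@@H](C(C)=C)[C@@]1(C)CC#C[Si](C)(C)C | intermediate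
5 | (5S,6R)-2,6-dimethyl-5-(prop-1-en-2-yl)-6-[(2Z)-3-(trimethylsilyl)prop-2-en-1-yl]cyclohex-2-en-1-one | O=C1C(C)=CC[C@@H](C(C)=C)[C@@]1(C)C/C=C\[Si](C)(C)C | intermediate
6 | (4aS,8aR)-2,5,5,8a-tetramethyl-4a,5,8,8a-tetrahydronaphthalen-1(4H)-one (cis-fused; C-9 ketone, C-2/C-3 and C-7/C-8 olefins) | O=C1C(C)=CC[C@H]2C(C)(C)C=CC[C@@]12C | intermediate
7 | (4aR,6S,7S,8aR)-7-acetoxy-6-iodo-2,5,5,8a-tetramethyl-4a,5,6,7,8,8a-hexahydronaphthalen-1(4H)-one (2β-OAc, 3α-I) | O=C1C(C)=CC[C@H]2C(C)(C)[C@H](I)[C@@H](OC(C)=O)C[C@@]12C | intermediate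
8 | (4aS,6R,7S,8aR)-7-acetoxy-6-hydroxy-2,5,5,8a-tetramethyl-4a,5,6,7,8,8a-hexahydronaphthalen-1(4H)-one (2β-OAc, 3β-OH) | O=C1C(C)=CC[C@H]2C(C)(C)[C@@H](O)[C@@H](OC(C)=O)C[C@@]12C | intermediate
9 | (4aS,6R,7S,8aR)-6,7-dihydroxy-2,5,5,8a-tetramethyl-4a,5,6,7,8,8a-hexahydronaphthalen-1(4H)-one (2β,3β-diol) | O=C1C(C)=CC[C@H]2C(C)(C)[C@@H](O)[C@@H](O)C[C@@]12C | intermediate
10 | 7α,8α-epoxy-2β,3β-dihydroxy ketone: the α-oxirane of 9 at C-7/C-8 (7R,8R) | O=C1[C@]2(C)O[C@@H]2C[C@H]3C(C)(C)[C@@H](O)[C@@H](O)C[C@@]13C | intermediate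
11 | (2R,3S,4aS,7R,8aR)-1,1,4a,6-tetramethyl-1,2,3,4,4a,7,8,8a-octahydronaphthalene-2,3,7-triol (2β,3β,7α-triol, C-8/C-9 olefin) | C1=C(C)[C@H](O)C[C@H]2C(C)(C)[C@@H](O)[C@@H](O)C[C@@]12C | intermediate
12 | cyclic phenylboronate of 11 across the 2β,3β-diol (7α-OH free) | C1=C(C)[C@H](O)C[C@H]2C(C)(C)[C@H]3OB(c4ccccc4)O[C@H]3C[C@@]12C | intermediate
13 | ethyl ester of 14 with the 2β,3β-diol held as cyclic phenylboronate | CCOC(=O)C[C@@H]1C(C)=CC[C@H]2C(C)(C)[C@H]3OB(c4ccccc4)O[C@H]3C[C@@]12C | intermediate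
14 | 2-[(1R,4aR,6R,7S,8aS)-6,7-dihydroxy-2,5,5,8a-tetramethyl-1,4,4a,5,6,7,8,8a-octahydronaphthalen-1-yl]acetic acid | OC(=O)C[C@@H]1C(C)=CC[C@H]2C(C)(C)[C@@H](O)[C@@H](O)C[C@@]12C | intermediate
15 | 3-methylbut-2-enal | CC(C)=CC=O | starting material
16 | (1E)-3-methylbuta-1,3-dien-1-yl acetate | CC(=C)/C=C/OC(C)=O | intermediate
17 | (2E)-5-[(1R,4aR,6R,7S,8aS)-6,7-dihydroxy-2,5,5,8a-tetramethyl-1,4,4a,5,6,7,8,8a-octahydronaphthalen-1-yl]-3-methylpent-2-en-1-yl acetate | CC(=O)OC/C=C(\C)CC[C@@H]1C(C)=CC[C@H]2C(C)(C)[C@@H](O)[C@@H](O)C[C@@]12C | target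

**Step count and risks**
Total step count: 10. Longest linear sequence: 9 (steps 1 to 8 and 10).

Most likely to fail, first: step 10 (the proposed new step). The acridinyl radical may return hydrogen to C-13 (giving the enol acetate isomer), the C-11 radical may be reduced before it adds, or it may take H-5 by a 1,5-shift. The fallback uses known chemistry, sets out from 14 and comes back at 17. LiAlH4 reduces the acid to 2-[(1R,4aR,6R,7S,8aS)-6,7-dihydroxy-2,5,5,8a-tetramethyl-1,4,4a,5,6,7,8,8a-octahydronaphthalen-1-yl]ethan-1-ol F4. I2, PPh3 and imidazole convert the primary hydroxyl selectively into (1R,4aR,6R,7S,8aS)-1-(2-iodoethyl)-2,5,5,8a-tetramethyl-1,4,4a,5,6,7,8,8a-octahydronaphthalene-6,7-diol F5. A nickel-catalysed reductive cross-electrophile coupling (NiI2, 4,4′-di-tert-butyl-2,2′-bipyridine, Zn, DMA) then joins C-12 to C-13 of (2E)-3-iodobut-2-en-1-yl acetate F6 with retention of olefin geometry; F6 is made by acetylating bought (2E)-3-iodobut-2-en-1-ol with Ac2O and pyridine.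

Second: step 4. The C-4 cation may lose a proton toward C-5 (isopropylidene, which erases the C-5 centre) or the vinylsilane may be protodesilylated before ring closure. The fallback sets out from 5 and comes back at 6. Mukaiyama hydration (Co(acac)2, PhSiH3, O2, i-PrOH) of the isopropenyl group gives the tertiary alcohol (5R,6R)-5-(2-hydroxypropan-2-yl)-2,6-dimethyl-6-[(2Z)-3-(trimethylsilyl)prop-2-en-1-yl]cyclohex-2-en-1-one F1. This is ionised with SnCl4 in CH2Cl2 at −78 °C, so the cation is generated irreversibly from an alcohol at low temperature and trapped by the vinylsilane.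

Third: step 5. Displacement at the neopentyl C-3 may be slow, a C-4 methyl may migrate, or the iodonium may form on the wrong face. The fallback sets out from 6 and comes back at 9. OsO4 (cat.) and NMO dihydroxylate the open α face to give (4aS,6S,7R,8aR)-6,7-dihydroxy-2,5,5,8a-tetramethyl-4a,5,6,7,8,8a-hexahydronaphthalen-1(4H)-one F2. Swern oxidation gives the ring A dione (4aS,8aR)-2,5,5,8a-tetramethyl-4a,5,8,8a-tetrahydro-4H-naphthalene-1,6,7-trione F3, present mainly as its diosphenol. NaBH4 in CH2Cl2–MeOH at −78 °C then delivers hydride to both ring A carbonyls from the open α face, giving the 2β,3β-diol; the hindered conjugated C-9 ketone is expected to survive.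

Further compounds
F1 | step 4 | (5R,6R)-5-(2-hydroxypropan-2-yl)-2,6-dimethyl-6-[(2Z)-3-(trimethylsilyl)prop-2-en-1-yl]cyclohex-2-en-1-one | O=C1C(C)=CC[C@@H](C(C)(C)O)[C@@]1(C)C/C=C\[Si](C)(C)C
F2 | step 5 | (4aS,6S,7R,8aR)-6,7-dihydroxy-2,5,5,8a-tetramethyl-4a,5,6,7,8,8a-hexahydronaphthalen-1(4H)-one | O=C1C(C)=CC[C@H]2C(C)(C)[C@H](O)[C@H](O)C[C@@]12C
F3 | step 5 | (4aS,8aR)-2,5,5,8a-tetramethyl-4a,5,8,8a-tetrahydro-4H-naphthalene-1,6,7-trione | O=C1C(C)=CC[C@H]2C(C)(C)C(=O)C(=O)C[C@@]12C
F4 | step 10 | 2-[(1R,4aR,6R,7S,8aS)-6,7-dihydroxy-2,5,5,8a-tetramethyl-1,4,4a,5,6,7,8,8a-octahydronaphthalen-1-yl]ethan-1-ol | OCC[C@@H]1C(C)=CC[C@H]2C(C)(C)[C@@H](O)[C@@H](O)C[C@@]12C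
F5 | step 10 | (1R,4aR,6R,7S,8aS)-1-(2-iodoethyl)-2,5,5,8a-tetramethyl-1,4,4a,5,6,7,8,8a-octahydronaphthalene-6,7-diol | ICC[C@@H]1C(C)=CC[C@H]2C(C)(C)[C@@H](O)[C@@H](O)C[C@@]12C
F6 | step 10 | (2E)-3-iodobut-2-en-1-yl acetate | C/C(I)=C\COC(C)=O
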